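## Analysis of the target

The target is an isoflavan-4-ol. Ring A, a benzene ring with methoxy groups at C6, C7 and C8 and a hydrogen at C5, is fused to the dihydropyran ring C (O1, C2, C3, C4); C4 carries a hydroxyl group and C3 carries ring B, a 2',5'-dihydroxy-3',4'-dimethoxyphenyl group. The only stereocentres are the neighbours C3 (S) and C4 (R), with ring B and the hydroxyl group on opposite faces of ring C (3,4-trans). Ring B is a hydroquinone and is oxidised to the quinone by air, quickly so in base. The C4 hydroxyl group is benzylic to a ring whose O1 (ortho) and C7 methoxy group (para) stabilise positive charge at C4, so acid causes ionisation, followed by loss of H3 or by closure of the free C2' hydroxyl group onto C4; hydrogenolysis threatens the same C–O bond. The difficulty is twofold: two contiguous stereocentres, of which C3 bears no heteroatom and is labile in any ketone precursor, must be set trans and in one absolute sense, and the last steps must avoid acid, oxidant and, if possible, hydrogen. The strategy rests on the vicinal bonds C3–C1' and C4–O in a trans relationship, with C4 the carbon best able to carry positive charge: this is the pattern left when an aryl group on C4 moves to C3 across the C3–C4 bond through a bridged ion and an oxygen nucleophile enters at C4 from the other face. The isomer with ring B on C4 and oxygen on C3, a trans-4-aryl-chroman-3-ol, is what an arene gives when it opens an aryl epoxide, so it can be made enantiopure from a cinnamyl alcohol.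

## Retrosynthetic reasoning

**17 to 16.** The two phenolic O–H bonds of ring B in target 17 are traced back to the aryl pivalates of 16. The free hydroquinone cannot be carried through a cationic step, and the C2' oxygen must be tied up while C4 is electron-poor. Cleavage of aryl esters by alkoxide needs neither acid nor hydrogen, so the benzylic C4–O bond is not put at risk; the forward step has only to exclude oxygen.

**16 to 14 (through 15).** This is the central disconnection. In 16 the bonds C3–C1' and C4–O are cut and replaced by C4–C1' and C3–O, which leads to mesylate 14 with ring B on C4 and the leaving group on C3. Cutting C3–C1' directly would pass through a ketone with an epimerisable C3, and cutting O1–C2 would leave an acyclic stereodiad to be built. The transposed pattern of 14, in contrast, comes from epoxide chemistry. Both stereocentres of 16 then derive from the single C3–O centre of 14 and its trans relationship to ring B. The forward reaction must make ring B leave C4 anti to the sulfonate through bridged ion 15 and let the solvent deliver oxygen to C4 from the opposite face.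

**14 to 13 to 11 (through 12).** The S–O bond of 14 goes back to alcohol 13, and the pivalates of 13 go back to the benzyl ethers of 11 through triol 12. The order matters. A free C2' phenol beside a C3 sulfonate would displace it in a five-membered closure, and a sulfonate of the electron-rich dibenzyl compound would ionise before it could be handled. Hydrogenolysis and acylation therefore come before sulfonylation. Benzyl ethers are kept for the earlier steps because an ester carbonyl ortho to the benzylic epoxide carbon could take part in the cyclisation and because esters are a liability under the basic coupling conditions. The forward step must acylate two phenols and leave the C3 alcohol free.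

**11 to 10.** The C4–C4a bond is cut, a retro Friedel–Crafts opening of an epoxide by ring A, which closes ring C in the 6-endo mode. The cut is made there because the only free ortho position of ring A is para to a methoxy group and the benzylic epoxide carbon is the electrophilic one. The forward reaction must proceed with inversion at the benzylic carbon so that trans epoxide 10 gives trans alcohol 11.

**10 to 8 and 9.** The O1–C2 ether bond is cut (Mitsunobu etherification at the primary carbinol). This brings in ring A complete, as purchased phenol 9, without touching the epoxide.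

**8 to 7.** The two C–O bonds of the oxirane are cut (Sharpless epoxidation). This is the only step that creates absolute configuration; the oxirane carbon next to the CH2O group becomes C3.

**7 to 6 to 4 and 5.** The bond between C1' of ring B and the alkene carbon is cut (Suzuki coupling of bromide 4 with alkenylboronate 5), and the silyl ether of 6 is removed to give 7. The (E)-alkene needed for the trans epoxide comes from the boronate.

**4 to 3 to 1 (through 2).** The C–Br bond, the two O–benzyl bonds and the quinone oxidation level are removed in turn. Ring B is bought with all four oxygens in place as quinone 1. The two free positions of 3 are equivalent, so the bromination needs no regiocontrol.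

## Alternatives that were turned down

**Alternative 1:** Ring A is built last from dimethyl squarate A2. The disconnection cuts C4a–C8a of ring A and O1–C2 of ring C, so an acyclic alkenyl chain must already hold C4 (silyloxy), C3 (ring B) and C2 (a sulfonate) with both stereocentres set. In the forward key step a 4-alkenyl-4-methoxycyclobutenone is heated, opens to a dienylketene and closes by six-electron electrocyclisation to the phenol; a carbonate base in the same pot lets the new C8a oxygen displace the C2 sulfonate and gives A1.
- For it: the crowded 6,7,8-trimethoxy pattern is made without any regiochemical question, the phenol oxygen appears exactly where O1 is needed, and ring C closes by a plain displacement in which C3 and C4 are never at risk. On that last point it is stronger than the chosen route.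
- Against it: the oxygenation pattern of ring A can be bought as phenol 9, so building it is effort without return. The real problem, an acyclic aryl/silyloxy stereodiad, is moved into a multi-step asymmetric synthesis of the chain. The thermolysis substrate carries an allylic silyl ether and a sulfonate at high temperature. The benzyl ethers of A1 must be removed by hydrogenolysis next to the benzylic C4–O bond.
- In comparison, the chosen strategy takes its stereochemistry from one catalytic epoxidation, buys both rings and reaches the key step in fewer operations.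

**Alternative 2:** Both aryl rings are joined to an (E)-alkenylboron unit that supplies C4, C3 and C2; the disconnection cuts C4–C4a and C3–C1' at once. The ate complex formed from ring A boronic ester A4 and the alkenyllithium reacts with ring B bromide A5 (the same compound as 4) under a palladium catalyst with a chiral ferrocenyl bisphosphine and a triflate additive. Ring B adds to C3 while ring A migrates from boron to C4, giving A3; oxidation of the C–B bond, desilylation and closure of O1–C2 would follow.
- For it: this is the most convergent plan, with three simple fragments and both stereocentres set in one catalytic enantioselective step. On convergence it is clearly stronger than the chosen route.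
- Against it: the migrating group is a hindered, very electron-rich aryl with an ortho silyloxy group, the electrophile is an ortho-substituted electron-rich bromide, and the alkenyl unit is substituted at its far end. Each of these lies at or beyond the comfortable scope of conjunctive coupling, and direct Suzuki coupling of the ate complex competes. Three more steps follow the coupling, among them a ring closure in the presence of a free benzylic alcohol.
- In comparison, the chosen strategy uses well-tried steps up to its key step and places its risk in one reaction whose failure modes can be read from the products.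

**Alternative 3:** Ring B is built last from dimethyl squarate A2. The disconnection cuts C1'–C2' (and the ring B bonds that come from the squarate), so enantiopure 3-ethynylchroman A7 with both stereocentres is needed first. Its acetylide is added to A2, and heating the 4-alkynyl-4-hydroxycyclobutenone opens it to an alkynylketene that closes onto the alkyne carbon bearing C3 and gives quinone A6.
- For it: ring B arrives with the right methoxy pattern at the quinone level and needs no phenol protecting groups; reduction of the quinone and fluoride desilylation are mild and neutral. This endgame is better than the basic ester cleavage of the chosen route.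
- Against it: A7, a trans-3-alkynyl-chroman-4-ol derivative, is a stereochemical problem of about the same size as the target itself. Its propargylic C3–H becomes acidic under the acetylide chemistry, and the thermolysis can divert to a five-membered ring closure.
- In comparison, the chosen strategy offers a clear origin for both stereocentres and uses purchased rings, and it accepts a more delicate final deprotection in exchange.

Key step: step 10

Remark on the chemistry: the Sharpless epoxidation of 7 with the D-tartrate ester is assumed to follow the usual facial rule for (E)-3-arylprop-2-en-1-ols and so to give the (2R,3R) epoxide. Ion 15 is a reactive intermediate and is listed because it is formed and consumed in the flask.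

## Route

**Step 1**
Reactants: 1 2,3-dimethoxy-1,4-benzoquinone
Product: 3 1,4-bis(benzyloxy)-2,3-dimethoxybenzene, via 2,3-dimethoxybenzene-1,4-diol 2 (not isolated)
Conditions: Na2S2O4, EtOAc/H2O, rt; organic phase dried and concentrated under argon; then BnBr, K2CO3, DMF, 60 °C
Reagents that add atoms: benzyl bromide, BrCc1ccccc1
Why: Dithionite reduces the quinone to the hydroquinone, which is alkylated twice at oxygen (Williamson ether synthesis); carrying 2 on without isolation avoids its re-oxidation by air.

**Step 2**
Reactants: 3 1,4-bis(benzyloxy)-2,3-dimethoxybenzene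
Product: 4 1-bromo-2,5-bis(benzyloxy)-3,4-dimethoxybenzene
Conditions: NBS (1.0 equiv), MeCN, 0 °C to rt, dark
Reagents that add atoms: N-bromosuccinimide, O=C1CCC(=O)N1Br
Why: Electrophilic aromatic bromination; the two free positions are equivalent by symmetry, each is para to a methoxy and ortho to a benzyloxy group, and the first bromine deactivates the ring against a second.

**Step 3**
Reactants: 4 1-bromo-2,5-bis(benzyloxy)-3,4-dimethoxybenzene; 5 (E)-2-[3-(tert-butyldimethylsilyloxy)prop-1-enyl]-4,4,5,5-tetramethyl-1,3,2-dioxaborolane
Product: 6 (E)-{3-[2,5-bis(benzyloxy)-3,4-dimethoxyphenyl]prop-2-enyloxy}(tert-butyl)dimethylsilane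
Conditions: Pd(OAc)2 (3 mol%), SPhos (6 mol%), K3PO4, toluene/H2O (10:1), 80 °C
Reagents that add atoms: none
Why: Suzuki–Miyaura coupling of an aryl bromide with an (E)-alkenyl pinacol boronate, which keeps the alkene geometry; the electron-rich, ortho-substituted bromide is the reason for the dialkylbiarylphosphine ligand.

**Step 4**
Reactants: 6 (E)-{3-[2,5-bis(benzyloxy)-3,4-dimethoxyphenyl]prop-2-enyloxy}(tert-butyl)dimethylsilane
Product: 7 (E)-3-[2,5-bis(benzyloxy)-3,4-dimethoxyphenyl]prop-2-en-1-ol
Conditions: Bu4NF, THF, 0 °C to rt
Reagents that add atoms: none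
Why: Fluoride cleavage of a primary silyl ether; the conditions are basic, which suits an electron-rich cinnamyl alcohol that would ionise in acid.

**Step 5**
Reactants: 7 (E)-3-[2,5-bis(benzyloxy)-3,4-dimethoxyphenyl]prop-2-en-1-ol
Product: 8 {(2R,3R)-3-[2,5-bis(benzyloxy)-3,4-dimethoxyphenyl]oxiran-2-yl}methanol
Conditions: Ti(OiPr)4 (10 mol%), D-(−)-diisopropyl tartrate (12 mol%), t-BuOOH (decane solution), 4 Å MS, CH2Cl2, −20 °C; NaOH/brine work-up; used at once
Reagents that add atoms: tert-butyl hydroperoxide, CC(C)(C)OO
Why: Sharpless asymmetric epoxidation of an (E)-allylic alcohol; the D-tartrate ligand delivers oxygen to the face that gives the (2R,3R) epoxy alcohol (the mirror image of the product formed from cinnamyl alcohol with the L-tartrate), and the (E)-alkene fixes the trans oxirane. Both stereocentres of the route are created here; the oxirane carbon next to CH2OH becomes C3 of the chroman.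

**Step 6**
Reactants: 8 {(2R,3R)-3-[2,5-bis(benzyloxy)-3,4-dimethoxyphenyl]oxiran-2-yl}methanol; 9 2,3,4-trimethoxyphenol
Product: 10 (2R,3R)-2-[2,5-bis(benzyloxy)-3,4-dimethoxyphenyl]-3-[(2,3,4-trimethoxyphenoxy)methyl]oxirane
Conditions: PPh3, DIAD, toluene, 0 °C to rt
Reagents that add atoms: none
Why: Mitsunobu etherification of a phenol at the primary carbinol; the reaction is neutral and touches neither oxirane carbon, so the configuration of 8 is kept.

**Step 7**
Reactants: 10 (2R,3R)-2-[2,5-bis(benzyloxy)-3,4-dimethoxyphenyl]-3-[(2,3,4-trimethoxyphenoxy)methyl]oxirane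
Product: 11 (3S,4R)-4-[2,5-bis(benzyloxy)-3,4-dimethoxyphenyl]-6,7,8-trimethoxychroman-3-ol (3,4-trans)
Conditions: FeBr3 (10 mol%), AgOSO2CF3 (30 mol%), CH2Cl2, 0 °C to rt
Reagents that add atoms: none
Why: Intramolecular Friedel–Crafts epoxy-arene cyclisation; the only free ortho position of ring A (para to a methoxy group) attacks the benzylic oxirane carbon in a 6-endo opening with inversion, so the trans epoxide gives the trans-4-aryl-chroman-3-ol. C3 keeps the configuration set in step 5, and its descriptor changes from R to S only because the ranking of its neighbours changes.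

**Step 8**
Reactants: 11 (3S,4R)-4-[2,5-bis(benzyloxy)-3,4-dimethoxyphenyl]-6,7,8-trimethoxychroman-3-ol
Product: 13 (3S,4S)-4-[3,4-dimethoxy-2,5-bis(pivaloyloxy)phenyl]-6,7,8-trimethoxychroman-3-ol (3,4-trans), via (3S,4R)-4-(2,5-dihydroxy-3,4-dimethoxyphenyl)-6,7,8-trimethoxychroman-3-ol 12 (not isolated)
Conditions: H2 (1 atm), Pd/C (10 wt%), EtOAc, rt; filtered and concentrated under argon; then PivCl (2.2 equiv), K2CO3, acetone, 0 °C to rt
Reagents that add atoms: pivaloyl chloride, CC(C)(C)C(Cl)=O
Why: Hydrogenolysis of the two benzyl ethers, then O-acylation of the two phenoxides; carbonate deprotonates the phenols but not the hindered secondary C3 alcohol, which therefore stays free. No stereocentre is touched; the C4 descriptor changes from R to S only because the C2' pivalate outranks ring A in the priority rules.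

**Step 9**
Reactants: 13 (3S,4S)-4-[3,4-dimethoxy-2,5-bis(pivaloyloxy)phenyl]-6,7,8-trimethoxychroman-3-ol
Product: 14 (3S,4S)-4-[3,4-dimethoxy-2,5-bis(pivaloyloxy)phenyl]-6,7,8-trimethoxychroman-3-yl methanesulfonate (3,4-trans)
Conditions: MsCl, Et3N, CH2Cl2, −20 to 0 °C; cold aqueous work-up, no chromatography
Reagents that add atoms: methanesulfonyl chloride, CS(Cl)(=O)=O
Why: Sulfonylation of a secondary alcohol through the sulfene, with the C–O bond and both stereocentres untouched; the two acyloxy groups make ring B a weaker neighbouring group than in 11, so 14 should survive a cold work-up in a non-ionising solvent.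

**Step 10**
Reactants: 14 (3S,4S)-4-[3,4-dimethoxy-2,5-bis(pivaloyloxy)phenyl]-6,7,8-trimethoxychroman-3-yl methanesulfonate
Product: 16 (3S,4R)-3-[3,4-dimethoxy-2,5-bis(pivaloyloxy)phenyl]-6,7,8-trimethoxychroman-4-ol (3,4-trans), via C1'-bridged phenonium ion 15 (not isolated)
Conditions: 2,6-lutidine (3 equiv), acetone/H2O (3:1), 50 °C
Reagents that add atoms: water, O
Why: Proposed new method: in the diaxial half-chair conformer of 14 (favoured by relief of the peri interaction with H5 and by the gauche relationship of the C3 oxygen to O1) the C4–C1' bond is anti-periplanar to the C3–O bond, so C1' of ring B, which is para to the C4' methoxy group, can displace the mesylate with inversion at C3 and give bridged ion 15. The three-membered ring of 15 opens at C4, because positive charge there is shared with O1 and the C7 methoxy group of ring A, and water adds to C4 on the face opposite the bridging aryl group, so that C3–C1' and C4–O are formed trans; no ring is closed, the bridge of 15 being transient. The closest known reaction type is the phenonium 1,2-aryl shift in the solvolysis of β-aryl alkyl sulfonates, to which the 2-aryl to 3-aryl shift of flavan-3-yl sulfonates also belongs; it has not been used to move an aryl group from C4 to C3 of a chroman. C3 is set by inversion of the C3–O centre from step 5 and C4 by anti opening of 15, so the enantiopurity of 14 is carried over; should 15 open fully to a planar C4 cation, the C3 aryl group shields its own face and the trans alcohol should still prevail. The step needs aryl migration to win over ring contraction (a shift of C4a or O1 would need the diequatorial conformer and a strained or poorly stabilised ion), over E2 elimination (H4 is syn to the mesylate and 2,6-lutidine is too weak and hindered to attack H2) and over loss of H3 from the cation (water is present in large excess). The pivalates keep the C2' oxygen from closing onto C4, and the buffer keeps the acid-labile benzylic alcohol of 16 from ionising again.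

**Step 11**
Reactants: 16 (3S,4R)-3-[3,4-dimethoxy-2,5-bis(pivaloyloxy)phenyl]-6,7,8-trimethoxychroman-4-ol
Product: 17 (3S,4R)-3-(2,5-dihydroxy-3,4-dimethoxyphenyl)-6,7,8-trimethoxychroman-4-ol (target)
Conditions: NaOMe (3 equiv), degassed MeOH, argon, 0 °C to rt; AcOH (3 equiv), 0 °C
Reagents that add atoms: none
Why: Transesterification of the two aryl pivalates to methyl pivalate by methoxide; neither stereocentre has an acidic hydrogen, so the configuration is kept. Oxygen is excluded because of the hydroquinone, and the quench is stoichiometric so that the benzylic alcohol next to a free C2' hydroxyl group never meets strong acid.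

## Compound list

1 | 2,3-dimethoxy-1,4-benzoquinone | COC1=C(OC)C(=O)C=CC1=O | starting material
2 | 2,3-dimethoxybenzene-1,4-diol | COc1c(O)ccc(O)c1OC | intermediate (not isolated)
3 | 1,4-bis(benzyloxy)-2,3-dimethoxybenzene | COc1c(OCc2ccccc2)ccc(OCc2ccccc2)c1OC | intermediate
4 | 1-bromo-2,5-bis(benzyloxy)-3,4-dimethoxybenzene | COc1c(OCc2ccccc2)cc(Br)c(OCc2ccccc2)c1OC | intermediate
5 | (E)-2-[3-(tert-butyldimethylsilyloxy)prop-1-enyl]-4,4,5,5-tetramethyl-1,3,2-dioxaborolane | CC(C)(C)[Si](C)(C)OC/C=C/B1OC(C)(C)C(C)(C)O1 | starting material
6 | (E)-{3-[2,5-bis(benzyloxy)-3,4-dimethoxyphenyl]prop-2-enyloxy}(tert-butyl)dimethylsilane | CC(C)(C)[Si](C)(C)OC/C=C/c1cc(OCc2ccccc2)c(OC)c(OC)c1OCc1ccccc1 | intermediate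
7 | (E)-3-[2,5-bis(benzyloxy)-3,4-dimethoxyphenyl]prop-2-en-1-ol | OC/C=C/c1cc(OCc2ccccc2)c(OC)c(OC)c1OCc1ccccc1 | intermediate
8 | {(2R,3R)-3-[2,5-bis(benzyloxy)-3,4-dimethoxyphenyl]oxiran-2-yl}methanol | OC[C@H]1O[C@@H]1c1cc(OCc2ccccc2)c(OC)c(OC)c1OCc1ccccc1 | intermediate
9 | 2,3,4-trimethoxyphenol | COc1ccc(O)c(OC)c1OC | starting material
10 | (2R,3R)-2-[2,5-bis(benzyloxy)-3,4-dimethoxyphenyl]-3-[(2,3,4-trimethoxyphenoxy)methyl]oxirane | COc1ccc(OC[C@H]2O[C@@H]2c2cc(OCc3ccccc3)c(OC)c(OC)c2OCc2ccccc2)c(OC)c1OC | intermediate
11 | (3S,4R)-4-[2,5-bis(benzyloxy)-3,4-dimethoxyphenyl]-6,7,8-trimethoxychroman-3-ol (trans) | COc1cc2c(c(OC)c1OC)OC[C@@H](O)[C@@H]2c1cc(OCc3ccccc3)c(OC)c(OC)c1OCc1ccccc1 | intermediate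
12 | (3S,4R)-4-(2,5-dihydroxy-3,4-dimethoxyphenyl)-6,7,8-trimethoxychroman-3-ol (trans) | COc1cc2c(c(OC)c1OC)OC[C@@H](O)[C@@H]2c1cc(O)c(OC)c(OC)c1O | intermediate (not isolated)
13 | (3S,4S)-4-[3,4-dimethoxy-2,5-bis(pivaloyloxy)phenyl]-6,7,8-trimethoxychroman-3-ol (trans) | COc1cc2c(c(OC)c1OC)OC[C@@H](O)[C@@H]2c1cc(OC(=O)C(C)(C)C)c(OC)c(OC)c1OC(=O)C(C)(C)C | intermediate
14 | (3S,4S)-4-[3,4-dimethoxy-2,5-bis(pivaloyloxy)phenyl]-6,7,8-trimethoxychroman-3-yl methanesulfonate (trans) | COc1cc2c(c(OC)c1OC)OC[C@@H](OS(C)(=O)=O)[C@@H]2c1cc(OC(=O)C(C)(C)C)c(OC)c(OC)c1OC(=O)C(C)(C)C | intermediate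
15 | phenonium ion: C1' of ring B bridges C3 and C4 on the face opposite the departed mesylate (spiro-cyclopropane arenium ion, drawn in its C4' oxocarbenium form, C2' pivalate turned away from ring C) | COc1cc2c(c(OC)c1OC)OC[C@H]3[C@@H]2[C@@]34C=C(OC(=O)C(C)(C)C)C(=[O+]C)C(OC)=C4OC(=O)C(C)(C)C | intermediate (not isolated)
16 | (3S,4R)-3-[3,4-dimethoxy-2,5-bis(pivaloyloxy)phenyl]-6,7,8-trimethoxychroman-4-ol (trans) | COc1cc2c(c(OC)c1OC)OC[C@H](c1cc(OC(=O)C(C)(C)C)c(OC)c(OC)c1OC(=O)C(C)(C)C)[C@H]2O | intermediate
17 | (3S,4R)-3-(2,5-dihydroxy-3,4-dimethoxyphenyl)-6,7,8-trimethoxychroman-4-ol (trans) | COc1cc2c(c(OC)c1OC)OC[C@H](c1cc(O)c(OC)c(OC)c1O)[C@H]2O | target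

## Step count and least certain steps

Total step count: 11. Longest linear sequence: 11 steps (1 to 17); boronate 5 and phenol 9 are purchased and enter at steps 3 and 6.

**Step 10 (key step, proposed new method).**
- What may go wrong: after the aryl shift, loss of the C3 proton from the C4 cation may outrun hydration, which would also erase the C3 stereocentre. Ring contraction by a shift of C4a or O1 may start from the diequatorial conformer. Ring B, damped by two acyloxy groups, may assist ionisation too weakly, so that slow direct substitution or elimination toward C2 takes over.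
- Fallback (known chemistry, no aryl shift): it sets out from phenol 9 and bromide 4 and rejoins the route at target 17. Base-catalysed addition of 9 to acrylonitrile gives 3-(2,3,4-trimethoxyphenoxy)propanenitrile F1, which CF3SO3H in CF3CO2H closes (Houben–Hoesch acylation) to 6,7,8-trimethoxychroman-4-one F2. Palladium-catalysed α-arylation of F2 with 4 (Pd(OAc)2, P(t-Bu)3·HBF4, NaOt-Bu, toluene) gives racemic 3-[2,5-bis(benzyloxy)-3,4-dimethoxyphenyl]-6,7,8-trimethoxychroman-4-one F3. Noyori transfer hydrogenation with RuCl(p-cymene)[(S,S)-TsDPEN] and HCO2H/Et3N, under dynamic kinetic resolution through the enol of F3, should give the cis alcohol (3S,4S)-3-[2,5-bis(benzyloxy)-3,4-dimethoxyphenyl]-6,7,8-trimethoxychroman-4-ol F4. Mitsunobu inversion at C4 with 4-nitrobenzoic acid gives the trans ester (3S,4R)-3-[2,5-bis(benzyloxy)-3,4-dimethoxyphenyl]-6,7,8-trimethoxychroman-4-yl 4-nitrobenzoate F5, and K2CO3 in MeOH gives the trans alcohol (3S,4R)-3-[2,5-bis(benzyloxy)-3,4-dimethoxyphenyl]-6,7,8-trimethoxychroman-4-ol F6. Hydrogenolysis (H2, Pd/C, EtOAc with a trace of Et3N) then gives 17.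

**Step 7.**
- What may go wrong: the Lewis acid opens the benzylic C–O bond, but a 1,2-hydride shift (Meinwald rearrangement) or intermolecular capture outruns ring closure, or a fully open cation lowers the trans selectivity.
- Fallback: it sets out from phenol 9 and bromide 4 and rejoins at 11, making the C4–C1' bond by opening a chromene oxide. O-Propargylation of 9 gives 1,2,3-trimethoxy-4-(prop-2-ynyloxy)benzene F7. Heating in N,N-diethylaniline (aryl propargyl ether Claisen rearrangement and ring closure) gives 6,7,8-trimethoxy-2H-chromene F8. Jacobsen epoxidation with (S,S)-N,N'-bis(3,5-di-tert-butylsalicylidene)-1,2-cyclohexanediamine manganese chloride and NaOCl gives (3R,4S)-3,4-epoxy-6,7,8-trimethoxychroman F9. 2,5-Bis(benzyloxy)-3,4-dimethoxyphenylmagnesium bromide F10, made from 4 and Mg, opens F9 at the benzylic C4 with inversion under CuI catalysis and gives 11.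

**Step 8.**
- What may go wrong: acylation may not stop at the phenols and may esterify the C3 alcohol, the hindered C2' phenol may be acylated incompletely, or the free hydroquinone may be oxidised by air between the two operations.
- Fallback: it sets out from 11 and rejoins at 13, masking the C3 alcohol so that acylation can be exhaustive. TBSOTf and 2,6-lutidine give tert-butyl{[(3S,4R)-4-[2,5-bis(benzyloxy)-3,4-dimethoxyphenyl]-6,7,8-trimethoxychroman-3-yl]oxy}dimethylsilane F11. Hydrogenolysis gives 2-[(3S,4R)-3-(tert-butyldimethylsilyloxy)-6,7,8-trimethoxychroman-4-yl]-5,6-dimethoxybenzene-1,4-diol F12. PivCl, Et3N and DMAP give (3S,4S)-3-(tert-butyldimethylsilyloxy)-4-[3,4-dimethoxy-2,5-bis(pivaloyloxy)phenyl]-6,7,8-trimethoxychroman F13, and HF·pyridine in THF gives 13.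

**Step 5.**
- What may go wrong: the electron-rich benzylic epoxide may be opened by alcohol or hydroperoxide on titanium before it can be isolated.
- Fallback: it sets out from alcohol 7 and phenol 9 and rejoins at 10, changing the order and the oxidant. Mitsunobu etherification first gives (E)-1-[3-(2,3,4-trimethoxyphenoxy)prop-1-enyl]-2,5-bis(benzyloxy)-3,4-dimethoxybenzene F14. Shi epoxidation (D-fructose-derived ketone, KHSO5, K2CO3 buffer, 0 °C), which runs at basic pH and gives (R,R) epoxides from (E)-aryl alkenes, then gives 10.

**Step 11.**
- What may go wrong: the hydroquinone may be oxidised in basic methanol, or the benzylic alcohol may ionise during the quench.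
- Fallback: it sets out from 16 and rejoins at 17, isolating the product at the quinone level. Methanolysis with K2CO3 in MeOH followed by deliberate air oxidation gives the stable 5-[(3S,4R)-4-hydroxy-6,7,8-trimethoxychroman-3-yl]-2,3-dimethoxy-1,4-benzoquinone F15, which is purified and then reduced with Na2S2O4 in EtOAc/H2O at neutral pH to give 17.

## Further compounds

F1 | step 10 | 3-(2,3,4-trimethoxyphenoxy)propanenitrile | COc1ccc(OCCC#N)c(OC)c1OC
F2 | step 10 | 6,7,8-trimethoxychroman-4-one | COc1cc2c(c(OC)c1OC)OCCC2=O
F3 | step 10 | rac-3-[2,5-bis(benzyloxy)-3,4-dimethoxyphenyl]-6,7,8-trimethoxychroman-4-one | COc1cc2c(c(OC)c1OC)OCC(c1cc(OCc3ccccc3)c(OC)c(OC)c1OCc1ccccc1)C2=O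
F4 | step 10 | (3S,4S)-3-[2,5-bis(benzyloxy)-3,4-dimethoxyphenyl]-6,7,8-trimethoxychroman-4-ol (cis) | COc1cc2c(c(OC)c1OC)OC[C@H](c1cc(OCc3ccccc3)c(OC)c(OC)c1OCc1ccccc1)[C@@H]2O
F5 | step 10 | (3S,4R)-3-[2,5-bis(benzyloxy)-3,4-dimethoxyphenyl]-6,7,8-trimethoxychroman-4-yl 4-nitrobenzoate (trans) | COc1cc2c(c(OC)c1OC)OC[C@H](c1cc(OCc3ccccc3)c(OC)c(OC)c1OCc1ccccc1)[C@H]2OC(=O)c1ccc(cc1)[N+](=O)[O-]
F6 | step 10 | (3S,4R)-3-[2,5-bis(benzyloxy)-3,4-dimethoxyphenyl]-6,7,8-trimethoxychroman-4-ol (trans) | COc1cc2c(c(OC)c1OC)OC[C@H](c1cc(OCc3ccccc3)c(OC)c(OC)c1OCc1ccccc1)[C@H]2O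
F7 | step 7 | 1,2,3-trimethoxy-4-(prop-2-ynyloxy)benzene | COc1ccc(OCC#C)c(OC)c1OC
F8 | step 7 | 6,7,8-trimethoxy-2H-chromene | COc1cc2c(c(OC)c1OC)OCC=C2
F9 | step 7 | (3R,4S)-3,4-epoxy-6,7,8-trimethoxychroman | COc1cc2c(c(OC)c1OC)OC[C@H]1O[C@H]12
F10 | step 7 | 2,5-bis(benzyloxy)-3,4-dimethoxyphenylmagnesium bromide | COc1c(OCc2ccccc2)cc([Mg]Br)c(OCc2ccccc2)c1OC
F11 | step 8 | tert-butyl{[(3S,4R)-4-[2,5-bis(benzyloxy)-3,4-dimethoxyphenyl]-6,7,8-trimethoxychroman-3-yl]oxy}dimethylsilane | COc1cc2c(c(OC)c1OC)OC[C@@H](O[Si](C)(C)C(C)(C)C)[C@@H]2c1cc(OCc3ccccc3)c(OC)c(OC)c1OCc1ccccc1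
F12 | step 8 | 2-[(3S,4R)-3-(tert-butyldimethylsilyloxy)-6,7,8-trimethoxychroman-4-yl]-5,6-dimethoxybenzene-1,4-diol | COc1cc2c(c(OC)c1OC)OC[C@@H](O[Si](C)(C)C(C)(C)C)[C@@H]2c1cc(O)c(OC)c(OC)c1O
F13 | step 8 | (3S,4S)-3-(tert-butyldimethylsilyloxy)-4-[3,4-dimethoxy-2,5-bis(pivaloyloxy)phenyl]-6,7,8-trimethoxychroman | COc1cc2c(c(OC)c1OC)OC[C@@H](O[Si](C)(C)C(C)(C)C)[C@@H]2c1cc(OC(=O)C(C)(C)C)c(OC)c(OC)c1OC(=O)C(C)(C)C
F14 | step 5 | (E)-1-[3-(2,3,4-trimethoxyphenoxy)prop-1-enyl]-2,5-bis(benzyloxy)-3,4-dimethoxybenzene | COc1ccc(OC/C=C/c2cc(OCc3ccccc3)c(OC)c(OC)c2OCc2ccccc2)c(OC)c1OC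
F15 | step 11 | 5-[(3S,4R)-4-hydroxy-6,7,8-trimethoxychroman-3-yl]-2,3-dimethoxy-1,4-benzoquinone | COc1cc2c(c(OC)c1OC)OC[C@H](C1=CC(=O)C(OC)=C(OC)C1=O)[C@H]2O
A1 | alternative 1 | (3S,4R)-3-[2,5-bis(benzyloxy)-3,4-dimethoxyphenyl]-4-(tert-butyldimethylsilyloxy)-6,7,8-trimethoxychroman | COc1cc2c(c(OC)c1OC)OC[C@H](c1cc(OCc3ccccc3)c(OC)c(OC)c1OCc1ccccc1)[C@H]2O[Si](C)(C)C(C)(C)C
A2 | alternative 1 | dimethyl squarate (3,4-dimethoxycyclobut-3-ene-1,2-dione) | COC1=C(OC)C(=O)C1=O
A3 | alternative 2 | pinacol boronic ester with boron and the 2-(tert-butyldimethylsilyloxy)-3,4,5-trimethoxyphenyl group on C4 and the 2,5-bis(benzyloxy)-3,4-dimethoxyphenyl and silyloxymethyl groups on C3 (configuration as in the SMILES) | CC(C)(C)[Si](C)(C)Oc1c(OC)c(OC)c(OC)cc1[C@H](B1OC(C)(C)C(C)(C)O1)[C@H](CO[Si](C)(C)C(C)(C)C)c1cc(OCc2ccccc2)c(OC)c(OC)c1OCc1ccccc1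
A4 | alternative 2 | 2-[2-(tert-butyldimethylsilyloxy)-3,4,5-trimethoxyphenyl]-4,4,5,5-tetramethyl-1,3,2-dioxaborolane | COc1cc(B2OC(C)(C)C(C)(C)O2)c(O[Si](C)(C)C(C)(C)C)c(OC)c1OC
A5 | alternative 2 | 1-bromo-2,5-bis(benzyloxy)-3,4-dimethoxybenzene | COc1c(OCc2ccccc2)cc(Br)c(OCc2ccccc2)c1OC
A6 | alternative 3 | 5-[(3S,4R)-4-(tert-butyldimethylsilyloxy)-6,7,8-trimethoxychroman-3-yl]-2,3-dimethoxy-1,4-benzoquinone | COc1cc2c(c(OC)c1OC)OC[C@H](C1=CC(=O)C(OC)=C(OC)C1=O)[C@H]2O[Si](C)(C)C(C)(C)C
A7 | alternative 3 | (3S,4R)-4-(tert-butyldimethylsilyloxy)-3-ethynyl-6,7,8-trimethoxychroman | COc1cc2c(c(OC)c1OC)OC[C@H](C#C)[C@H]2O[Si](C)(C)C(C)(C)C
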